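**Retrosynthetic overview**
1. Target 21 ⇐ 20: the ring C quinone is unmasked last by oxidative demethylation of a 5,6,8-trimethoxy arene.
2. 20 ⇐ 18: the lactone bridge across ring A is closed by oxidising a 4-alkyl-1-naphthol to its para-quinone methide, which is trapped by the C1 carboxylic acid.
3. 18 ⇐ 15: ring B is built by intramolecular aldol condensation/aromatisation of an aryl methyl ketone onto the ring A ketone (key ring closure).
4. 15 ⇐ 8 + 14: a Pd-catalysed α-arylation joins the ring A silyl enol ether (from cyclohexanone, quaternary centre by valine-enamine methylation) to the ring C bromoacetophenone (from 1,2,4-trimethoxybenzene).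
5. Ring order: A and C prepared separately, then B (aldol), then the lactone bridge, then the quinone.

Assumption: in step 3 the lithio-enamine of L-valine tert-butyl ester, with THF as the only donor (no HMPA), is methylated anti to the valine isopropyl group, which gives (S)-7; rotation and ee of 7 are checked before use.

Positions in the tricyclic compounds follow phenanthrene numbering.

**Ring A fragment**

Step 1
Reactants: 1 cyclohexanone
Product: 2 methyl 2-oxocyclohexane-1-carboxylate
Conditions: NaH (2.2 equiv), dimethyl carbonate, THF, reflux; then aq. HCl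
Reagents that add atoms: dimethyl carbonate, COC(=O)OC
Why: Claisen-type C-carbomethoxylation of the ketone enolate, driven by irreversible deprotonation of the β-keto ester formed; the α-centre is racemic and becomes sp2 in step 2.

Step 2
Reactants: 2 methyl 2-oxocyclohexane-1-carboxylate; 3 tert-butyl L-valinate (free base)
Product: 4 tert-butyl (2S)-2-{[2-(methoxycarbonyl)cyclohex-1-en-1-yl]amino}-3-methylbutanoate
Conditions: BF3·OEt2 (3 mol %), toluene, reflux, Dean–Stark
Reagents that add atoms: none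
Why: acid-catalysed condensation of the β-keto ester with the primary amine gives the conjugated, N–H···O=C hydrogen-bonded enamino ester with azeotropic removal of water; the valine centre is untouched.

Step 3
Reactants: 4 tert-butyl (2S)-2-{[2-(methoxycarbonyl)cyclohex-1-en-1-yl]amino}-3-methylbutanoate
Product: 7 methyl (1S)-1-methyl-2-oxocyclohexane-1-carboxylate, via lithio-enamine 5 (not isolated), via methylated imine 6 (not isolated)
Conditions: LiN(iPr)2 (1.2 equiv), THF, −78 °C; MeI, −78 → −20 °C; then 1 M aq. HCl, 25 °C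
Reagents that add atoms: iodomethane, CI; water, O
Why: Koga-type asymmetric alkylation of a chiral lithio-enamine, in which lithium is chelated by nitrogen and both ester carbonyls so that methyl iodide enters the face anti to the valine isopropyl group and sets the quaternary centre as S; mild acid hydrolysis of the imine releases the ketone and the auxiliary 3.

Step 4
Reactants: 7 methyl (1S)-1-methyl-2-oxocyclohexane-1-carboxylate
Product: 8 methyl (1S)-1-methyl-2-[(trimethylsilyl)oxy]cyclohex-2-ene-1-carboxylate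
Conditions: TMSOTf (1.2 equiv), Et3N (1.5 equiv), CH2Cl2, 0 °C
Reagents that add atoms: trimethylsilyl trifluoromethanesulfonate, C[Si](C)(C)OS(=O)(=O)C(F)(F)F
Why: soft enolisation and O-silylation of the ketone; only one α-CH2 exists, so a single enol ether forms, and the quaternary centre has no α-hydrogen and cannot racemise.

**Ring C fragment**

Step 5
Reactants: 9 1,2,4-trimethoxybenzene
Product: 11 2-(2,3,6-trimethoxyphenyl)propan-2-ol, via aryllithium 10 (not isolated)
Conditions: n-BuLi (1.1 equiv), THF, 0 → 25 °C; acetone, −78 → 25 °C; then H2O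
Reagents that add atoms: acetone, CC(C)=O
Why: directed ortho-metalation at C3, the position flanked by two methoxy groups, followed by 1,2-addition of the aryllithium to acetone.

Step 6
Reactants: 11 2-(2,3,6-trimethoxyphenyl)propan-2-ol
Product: 12 1,2,4-trimethoxy-3-(propan-2-yl)benzene
Conditions: Et3SiH (3 equiv), CF3CO2H, CH2Cl2, 0 → 25 °C
Reagents that add atoms: none
Why: ionic hydrogenation, in which the tertiary benzylic alcohol ionises in acid and the cation is reduced by hydride transfer from the silane.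

Step 7
Reactants: 12 1,2,4-trimethoxy-3-(propan-2-yl)benzene
Product: 13 1-[2,4,5-trimethoxy-3-(propan-2-yl)phenyl]ethan-1-one
Conditions: AcCl (1.2 equiv), SnCl4 (1.2 equiv), CH2Cl2, −10 → 0 °C
Reagents that add atoms: acetyl chloride, CC(Cl)=O
Why: Friedel–Crafts acylation at C5 of 12, which is para to the 2-methoxy and ortho to the 4-methoxy group; SnCl4 is mild enough not to cleave the methoxy group ortho to the new ketone.

Step 8
Reactants: 13 1-[2,4,5-trimethoxy-3-(propan-2-yl)phenyl]ethan-1-one
Product: 14 1-[2-bromo-3,4,6-trimethoxy-5-(propan-2-yl)phenyl]ethan-1-one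
Conditions: NBS (1.05 equiv), MeCN, 0 → 25 °C, dark
Reagents that add atoms: N-bromosuccinimide, O=C1CCC(=O)N1Br
Why: electrophilic aromatic bromination at the only free ring position (ortho to a methoxy group, para to isopropyl); the polar, acid-free medium disfavours enol bromination of the acetyl group.

**Union and completion**

Step 9
Reactants: 8 methyl (1S)-1-methyl-2-[(trimethylsilyl)oxy]cyclohex-2-ene-1-carboxylate (1.3 equiv); 14 1-[2-bromo-3,4,6-trimethoxy-5-(propan-2-yl)phenyl]ethan-1-one
Product: 15 methyl (1S,3RS)-3-[2-acetyl-3,5,6-trimethoxy-4-(propan-2-yl)phenyl]-1-methyl-2-oxocyclohexane-1-carboxylate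
Conditions: Pd(OAc)2 (5 mol %), P(t-Bu)3 (10 mol %), ZnF2 (0.5 equiv), CsF (1.0 equiv), DMF, 85 °C
Reagents that add atoms: none
Why: Pd-catalysed α-arylation of a silyl enol ether: zerovalent palladium inserts into the C–Br bond, the fluoride-activated enol silane transmetalates and reductive elimination forms the aryl–C3 bond, under conditions too weakly basic to enolise the aryl methyl ketone. The new C3 centre is uncontrolled and becomes aromatic in step 10, and any onward cyclisation at this stage converges there.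

Step 10
Reactants: 15 methyl (1S,3RS)-3-[2-acetyl-3,5,6-trimethoxy-4-(propan-2-yl)phenyl]-1-methyl-2-oxocyclohexane-1-carboxylate
Product: 18 (1S)-9-hydroxy-5,6,8-trimethoxy-1-methyl-7-(propan-2-yl)-1,2,3,4-tetrahydrophenanthrene-1-carboxylic acid, via aldol adduct 16 (not isolated), via naphthol ester 17 (not isolated)
Conditions: KOtBu (1.5 equiv), THF/t-BuOH, 0 → 25 °C, degassed; then KOH (5 equiv), MeOH–H2O, 80 °C; then 1 M HCl
Reagents that add atoms: potassium hydroxide, [K+].[OH-]
Why: intramolecular aldol condensation, in which the methyl ketone enolate closes a six-membered ring onto the ring A ketone and loss of water with tautomerisation gives the aromatic naphthol; the non-nucleophilic base avoids retro-Claisen opening of the non-enolisable β-keto ester, hydroxide then saponifies the ester, and the quaternary centre is untouched.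

Step 11
Reactants: 18 (1S)-9-hydroxy-5,6,8-trimethoxy-1-methyl-7-(propan-2-yl)-1,2,3,4-tetrahydrophenanthrene-1-carboxylic acid
Product: 20 (1S,4R)-4,9-dihydroxy-5,6,8-trimethoxy-1-methyl-7-(propan-2-yl)-1,2,3,4-tetrahydrophenanthrene-1-carboxylic acid 1,4-lactone, via quinone methide 19 (not isolated)
Conditions: DDQ (1.1 equiv), anhydrous 1,4-dioxane, 25 °C
Reagents that add atoms: none
Why: DDQ oxidises the 4-alkyl-1-naphthol to its para-quinone methide, and intramolecular 1,6-addition (oxa-Michael) of the carboxylic acid to the methide carbon re-aromatises ring B and closes the bicyclo[2.2.2] lactone. The acid can reach C4 only from its own face, so the C1 centre fixes C4 as R, and the bridgehead product cannot be re-oxidised; the transformation parallels carnosic acid → carnosol.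

Step 12
Reactants: 20 (1S,4R)-4,9-dihydroxy-5,6,8-trimethoxy-1-methyl-7-(propan-2-yl)-1,2,3,4-tetrahydrophenanthrene-1-carboxylic acid 1,4-lactone
Product: 21 (1S,4R)-4,9-dihydroxy-6-methoxy-1-methyl-5,8-dioxo-7-(propan-2-yl)-1,2,3,4,5,8-hexahydrophenanthrene-1-carboxylic acid 1,4-lactone (target)
Conditions: (NH4)2Ce(NO3)6 (2.5 equiv), MeCN–H2O (3:1), 0 °C, 15 min
Reagents that add atoms: water, O
Why: oxidative demethylation of the para-related 5- and 8-methoxy groups of the most electron-rich ring by tetravalent cerium gives the para-quinone; the 6-methoxy group stays as a vinylogous ester, the 9-OH becomes the hydrogen-bonded peri-hydroxyl, and neither stereocentre is touched.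

**Compound list**
1 | cyclohexanone | O=C1CCCCC1 | starting material
2 | methyl 2-oxocyclohexane-1-carboxylate (racemic, keto form) | COC(=O)C1CCCCC1=O | intermediate
3 | tert-butyl L-valinate, tert-butyl (2S)-2-amino-3-methylbutanoate (free base from the commercial hydrochloride) | CC(C)[C@H](N)C(=O)OC(C)(C)C | starting material
4 | tert-butyl (2S)-2-{[2-(methoxycarbonyl)cyclohex-1-en-1-yl]amino}-3-methylbutanoate | COC(=O)C1=C(N[C@@H](C(C)C)C(=O)OC(C)(C)C)CCCC1 | intermediate
5 | N-lithio derivative of 4 (lithio-enamine) | COC(=O)C1=C(N([Li])[C@@H](C(C)C)C(=O)OC(C)(C)C)CCCC1 | intermediate (not isolated)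
6 | methyl (1S)-2-{[(2S)-1-(tert-butoxy)-3-methyl-1-oxobutan-2-yl]imino}-1-methylcyclohexane-1-carboxylate | C[C@]1(C(=O)OC)CCCCC1=N[C@@H](C(C)C)C(=O)OC(C)(C)C | intermediate (not isolated)
7 | methyl (1S)-1-methyl-2-oxocyclohexane-1-carboxylate | C[C@]1(C(=O)OC)CCCCC1=O | intermediate
8 | methyl (1S)-1-methyl-2-[(trimethylsilyl)oxy]cyclohex-2-ene-1-carboxylate | C[C@]1(C(=O)OC)CCCC=C1O[Si](C)(C)C | intermediate
9 | 1,2,4-trimethoxybenzene | COc1ccc(OC)c(OC)c1 | starting material
10 | (2,3,6-trimethoxyphenyl)lithium | [Li]c1c(OC)ccc(OC)c1OC | intermediate (not isolated)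
11 | 2-(2,3,6-trimethoxyphenyl)propan-2-ol | CC(C)(O)c1c(OC)ccc(OC)c1OC | intermediate
12 | 1,2,4-trimethoxy-3-(propan-2-yl)benzene | CC(C)c1c(OC)ccc(OC)c1OC | intermediate
13 | 1-[2,4,5-trimethoxy-3-(propan-2-yl)phenyl]ethan-1-one | CC(C)c1c(OC)c(C(C)=O)cc(OC)c1OC | intermediate
14 | 1-[2-bromo-3,4,6-trimethoxy-5-(propan-2-yl)phenyl]ethan-1-one | CC(C)c1c(OC)c(C(C)=O)c(Br)c(OC)c1OC | intermediate
15 | methyl (1S,3RS)-3-[2-acetyl-3,5,6-trimethoxy-4-(propan-2-yl)phenyl]-1-methyl-2-oxocyclohexane-1-carboxylate (C3 epimers) | C[C@]1(C(=O)OC)CCCC(c2c(OC)c(OC)c(C(C)C)c(OC)c2C(C)=O)C1=O | intermediate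
16 | methyl (1S)-10a-hydroxy-5,6,8-trimethoxy-1-methyl-9-oxo-7-(propan-2-yl)-1,2,3,4,4a,9,10,10a-octahydrophenanthrene-1-carboxylate (C4a/C10a isomers) | C[C@]1(C(=O)OC)CCCC2c3c(OC)c(OC)c(C(C)C)c(OC)c3C(=O)CC12O | intermediate (not isolated)
17 | methyl (1S)-9-hydroxy-5,6,8-trimethoxy-1-methyl-7-(propan-2-yl)-1,2,3,4-tetrahydrophenanthrene-1-carboxylate | C[C@]1(C(=O)OC)CCCc2c1cc(O)c1c(OC)c(C(C)C)c(OC)c(OC)c21 | intermediate (not isolated)
18 | (1S)-9-hydroxy-5,6,8-trimethoxy-1-methyl-7-(propan-2-yl)-1,2,3,4-tetrahydrophenanthrene-1-carboxylic acid | C[C@]1(C(=O)O)CCCc2c1cc(O)c1c(OC)c(C(C)C)c(OC)c(OC)c21 | intermediate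
19 | (1S)-5,6,8-trimethoxy-1-methyl-9-oxo-7-(propan-2-yl)-1,2,3,9-tetrahydrophenanthrene-1-carboxylic acid (para-quinone methide) | C[C@]1(C(=O)O)CCC=C2C1=CC(=O)c1c(OC)c(C(C)C)c(OC)c(OC)c12 | intermediate (not isolated)
20 | (1S,4R)-4,9-dihydroxy-5,6,8-trimethoxy-1-methyl-7-(propan-2-yl)-1,2,3,4-tetrahydrophenanthrene-1-carboxylic acid 1,4-lactone | COc1c(C(C)C)c(OC)c2c(O)cc3c(c2c1OC)[C@H]1CC[C@]3(C)C(=O)O1 | intermediate
21 | (1S,4R)-4,9-dihydroxy-6-methoxy-1-methyl-5,8-dioxo-7-(propan-2-yl)-1,2,3,4,5,8-hexahydrophenanthrene-1-carboxylic acid 1,4-lactone | COC1=C(C(C)C)C(=O)c2c(O)cc3c(c2C1=O)[C@H]1CC[C@]3(C)C(=O)O1 | target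

**Step count**
Total: 12 steps. Longest linear sequence: 8 steps (steps 1–4 then 9–12, or equally steps 5–8 then 9–12).

**Steps most likely to fail, with fallbacks**

Step 9 (coupling of a hexasubstituted aryl bromide at a hindered enolate carbon). The fallback sets out from 8 and 14 and comes back at 15, replacing the enolate arylation by an sp2–sp2 coupling followed by hydrogenation. Saegusa oxidation of 8 (Pd(OAc)2 10 mol %, O2, DMSO, 25 °C) gives methyl (1S)-1-methyl-2-oxocyclohex-3-ene-1-carboxylate F1, which is iodinated at the α-carbon (I2, pyridine, CH2Cl2) to methyl (1S)-3-iodo-1-methyl-2-oxocyclohex-3-ene-1-carboxylate F2. In parallel, Miyaura borylation of 14 (bis(pinacolato)diboron, KOAc, Pd(OAc)2/SPhos, dioxane, 90 °C) gives 1-[3,4,6-trimethoxy-5-(propan-2-yl)-2-(4,4,5,5-tetramethyl-1,3,2-dioxaborolan-2-yl)phenyl]ethan-1-one F3. Suzuki coupling of F2 and F3 under mild, nearly neutral conditions (PdCl2(PhCN)2, AsPh3, Ag2O, THF–H2O, 25 °C) gives methyl (1S)-3-[2-acetyl-3,5,6-trimethoxy-4-(propan-2-yl)phenyl]-1-methyl-2-oxocyclohex-3-ene-1-carboxylate F4. Hydrogenation of the enone C=C (H2 1 atm, Pd/C, EtOAc) then returns 15.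

Step 11 (the quinone methide may isomerise or oligomerise before the acid closes the strained bridge). The fallback sets out from 18 and comes back at 20, forming the C–O bond by lactonisation of a benzylic alcohol instead. Benzylic oxidation of 18 in wet solvent (DDQ 2.2 equiv, dioxane–H2O 9:1) gives (1S)-9-hydroxy-5,6,8-trimethoxy-1-methyl-4-oxo-7-(propan-2-yl)-1,2,3,4-tetrahydrophenanthrene-1-carboxylic acid F5. Reduction (NaBH4, EtOH, 0 °C) gives (1S)-4,9-dihydroxy-5,6,8-trimethoxy-1-methyl-7-(propan-2-yl)-1,2,3,4-tetrahydrophenanthrene-1-carboxylic acid F6 as a mixture of C4 epimers. Treatment with TsOH (cat.) in toluene at 60 °C closes the lactone 20: the cis epimer lactonises directly and the trans epimer ionises to the para-hydroxy-stabilised benzylic cation and converges.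

Step 12 (the free naphthol ring may be oxidised in competition with ring C, or an ortho- or 1,5-quinone may form). The fallback sets out from 20 and comes back at 21, deactivating ring B before the oxidation. Acetylation of 20 (Ac2O, pyridine, DMAP, CH2Cl2) gives (1S,4R)-9-acetoxy-4-hydroxy-5,6,8-trimethoxy-1-methyl-7-(propan-2-yl)-1,2,3,4-tetrahydrophenanthrene-1-carboxylic acid 1,4-lactone F7. Oxidation with (NH4)2Ce(NO3)6 in MeCN–H2O at 0 °C, now confined to the trimethoxy ring, gives (1S,4R)-9-acetoxy-4-hydroxy-6-methoxy-1-methyl-5,8-dioxo-7-(propan-2-yl)-1,2,3,4,5,8-hexahydrophenanthrene-1-carboxylic acid 1,4-lactone F8. Brief methanolysis of the peri-acetate (K2CO3 0.2 equiv, MeOH, 0 °C, then dilute HCl) returns 21.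

**Further compounds**
F1 | step 9 | methyl (1S)-1-methyl-2-oxocyclohex-3-ene-1-carboxylate | C[C@]1(C(=O)OC)CCC=CC1=O
F2 | step 9 | methyl (1S)-3-iodo-1-methyl-2-oxocyclohex-3-ene-1-carboxylate | C[C@]1(C(=O)OC)CCC=C(I)C1=O
F3 | step 9 | 1-[3,4,6-trimethoxy-5-(propan-2-yl)-2-(4,4,5,5-tetramethyl-1,3,2-dioxaborolan-2-yl)phenyl]ethan-1-one | CC(C)c1c(OC)c(C(C)=O)c(B2OC(C)(C)C(C)(C)O2)c(OC)c1OC
F4 | step 9 | methyl (1S)-3-[2-acetyl-3,5,6-trimethoxy-4-(propan-2-yl)phenyl]-1-methyl-2-oxocyclohex-3-ene-1-carboxylate | C[C@]1(C(=O)OC)CCC=C(c2c(OC)c(OC)c(C(C)C)c(OC)c2C(C)=O)C1=O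
F5 | step 11 | (1S)-9-hydroxy-5,6,8-trimethoxy-1-methyl-4-oxo-7-(propan-2-yl)-1,2,3,4-tetrahydrophenanthrene-1-carboxylic acid | C[C@]1(C(=O)O)CCC(=O)c2c1cc(O)c1c(OC)c(C(C)C)c(OC)c(OC)c21
F6 | step 11 | (1S)-4,9-dihydroxy-5,6,8-trimethoxy-1-methyl-7-(propan-2-yl)-1,2,3,4-tetrahydrophenanthrene-1-carboxylic acid (C4 epimers) | C[C@]1(C(=O)O)CCC(O)c2c1cc(O)c1c(OC)c(C(C)C)c(OC)c(OC)c21
F7 | step 12 | (1S,4R)-9-acetoxy-4-hydroxy-5,6,8-trimethoxy-1-methyl-7-(propan-2-yl)-1,2,3,4-tetrahydrophenanthrene-1-carboxylic acid 1,4-lactone | COc1c(C(C)C)c(OC)c2c(OC(C)=O)cc3c(c2c1OC)[C@H]1CC[C@]3(C)C(=O)O1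
F8 | step 12 | (1S,4R)-9-acetoxy-4-hydroxy-6-methoxy-1-methyl-5,8-dioxo-7-(propan-2-yl)-1,2,3,4,5,8-hexahydrophenanthrene-1-carboxylic acid 1,4-lactone | COC1=C(C(C)C)C(=O)c2c(OC(C)=O)cc3c(c2C1=O)[C@H]1CC[C@]3(C)C(=O)O1
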